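**Retrosynthetic overview**
- Target ⇒ (R)-2-allyl-4-aryloxy-4,5-dimethoxycyclohexa-2,5-dienone: 1,4-reduction of the only reactive enone arm, then face-selective protonation at C6.
- Dienone ⇒ two molecules of 2-allyl-4,5-dimethoxyphenol by oxidative O–C4 coupling (the target is a dihydro-dimer of this phenol). The mixed-ketal carbon arises from a planar cation, so it is formed racemic and resolved.
- Allylphenol ⇒ allylsilane + 3,4,4-trimethoxycyclohexa-2,5-dienone. This is the only C–C bond-forming step; the quinone monoketal serves as an ortho-cation (vinylogous enolonium) of the phenol, so two innately nucleophilic carbons are joined. It supplies both ring–allyl bonds of the target.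
- Quinone monoketal ⇒ 3,4-dimethoxyphenol + methanol.
- No ring is constructed: the cyclohexenone is a dearomatised benzene ring (order: dearomatise → allylate/rearomatise → dearomatise → reduce).

Assumption: the SMILES is read as (4R,6S) with C1 = C=O, C3 = vinylic C–OMe, C4 = ketal carbon, C6 = allyl carbon; the C6 allyl and C4 aryloxy groups are cis.

**Step 1**
Reactants: 1 3,4-dimethoxyphenol; 2 methanol
Product: 3 3,4,4-trimethoxycyclohexa-2,5-dien-1-one
Conditions: PhI(OAc)2 (1.05 equiv), MeOH, 0 °C, 20 min
Reagents that add atoms: methanol, CO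
Why: Hypervalent-iodine oxidative dearomatization of a p-methoxyphenol, in which methanol adds to the methoxy-bearing para carbon of the oxidised phenol to give the p-quinone monoketal; no stereocentre is formed.

**Step 2 (key step)**
Reactants: 3 3,4,4-trimethoxycyclohexa-2,5-dien-1-one; 4 allyltrimethylsilane
Product: 7 2-allyl-4,5-dimethoxyphenol, via oxocarbenium triflate 5 (not isolated), via 6-allyl-3,4-dimethoxycyclohexa-2,4-dien-1-one 6 (not isolated)
Conditions: 4 (3 equiv), TMSOTf (10 mol %), CH2Cl2, −78 → −40 °C, slow addition of 3; aq. NaHCO3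
Reagents that add atoms: allyltrimethylsilane, C=CC[Si](C)(C)C
Why: Proposed new method: TMSOTf ionises the ketal to cation 5, a vinylogous enolonium (ortho-cation of the phenol) whose unhindered C6 terminus (α to C=O; C2 is flanked by OMe) is attacked SN2′-fashion by the allylsilane, the silyl group is lost as MeOSiMe3 and dienone 6 tautomerises to phenol 7, so two innately nucleophilic carbons (phenol ortho-C and allylsilane γ-C) are joined; the closest known reactions are the Hosomi–Sakurai allylation of acetals and the acid-promoted SN2′ couplings of quinone monoketals with arenes and alkenes; no stereocentre is formed.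

**Step 3**
Reactants: 7 2-allyl-4,5-dimethoxyphenol (2 equiv; one molecule is oxidised, the other is the O-nucleophile)
Product: 8 rac-2-allyl-4-(2-allyl-4,5-dimethoxyphenoxy)-4,5-dimethoxycyclohexa-2,5-dien-1-one
Conditions: PhI(OAc)2 (0.5 equiv, added over 30 min), CH2Cl2, −30 °C; aq. NaHCO3
Reagents that add atoms: none
Why: Oxidative dearomatization (oxidative phenol O–C4 coupling) in which the methoxy-bearing para carbon of the oxidised phenol is captured by the phenolic oxygen of a second molecule of 7 to give the mixed aryl methyl quinone monoketal; the new C4 stereocentre comes from a planar cation and is racemic.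

**Step 4**
Reactants: 8 rac-2-allyl-4-(2-allyl-4,5-dimethoxyphenoxy)-4,5-dimethoxycyclohexa-2,5-dien-1-one
Product: 9 (R)-2-allyl-4-(2-allyl-4,5-dimethoxyphenoxy)-4,5-dimethoxycyclohexa-2,5-dien-1-one
Conditions: preparative HPLC, immobilised amylose tris(3,5-dimethylphenylcarbamate) phase, hexane/i-PrOH, rt
Reagents that add atoms: none
Why: Enantiomer separation on a chiral stationary phase fixes C4 as R (>99% ee, assigned by ECD), chosen because this O,O-ketal centre offers no handle for asymmetric induction and is configurationally stable under neutral conditions.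

**Step 5**
Reactants: 9 (R)-2-allyl-4-(2-allyl-4,5-dimethoxyphenoxy)-4,5-dimethoxycyclohexa-2,5-dien-1-one
Product: 11 (4R,6S)-6-allyl-4-(2-allyl-4,5-dimethoxyphenoxy)-3,4-dimethoxycyclohex-2-en-1-one, via copper(I) dienolate 10 (not isolated)
Conditions: [(Ph3P)CuH]6 (5 mol %), PhMe2SiH (1.5 equiv), t-BuOH (2 equiv), toluene, −20 → 0 °C; pH 7 buffer
Reagents that add atoms: none
Why: CuH-catalysed (Stryker-type) conjugate reduction touches only the allyl-substituted enone arm (the β-methoxy-enone arm is a deactivated vinylogous ester and isolated alkenes are inert), and kinetic axial protonation of enolate 10 by bulky t-BuOH should occur on the face syn to the small pseudo-axial OMe and anti to the aryloxy group, placing allyl cis to OAr (6S) while C4 is untouched.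

**Compound list**
1 | 3,4-dimethoxyphenol | COc1ccc(O)cc1OC | starting material
2 | methanol | CO | starting material
3 | 3,4,4-trimethoxycyclohexa-2,5-dien-1-one | COC1=CC(=O)C=CC1(OC)OC | intermediate
4 | allyltrimethylsilane | C=CC[Si](C)(C)C | starting material
5 | (2-methoxy-4-oxocyclohexa-2,5-dien-1-ylidene)(methyl)oxonium triflate | COC1=CC(=O)C=CC1=[O+]C.[O-]S(=O)(=O)C(F)(F)F | intermediate (not isolated)
6 | 6-allyl-3,4-dimethoxycyclohexa-2,4-dien-1-one | C=CCC1C=C(OC)C(OC)=CC1=O | intermediate (not isolated)
7 | 2-allyl-4,5-dimethoxyphenol | C=CCc1cc(OC)c(OC)cc1O | intermediate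
8 | rac-2-allyl-4-(2-allyl-4,5-dimethoxyphenoxy)-4,5-dimethoxycyclohexa-2,5-dien-1-one | C=CCc1cc(OC)c(OC)cc1OC1(OC)C=C(CC=C)C(=O)C=C1OC | intermediate
9 | (R)-2-allyl-4-(2-allyl-4,5-dimethoxyphenoxy)-4,5-dimethoxycyclohexa-2,5-dien-1-one | C=CCc1cc(OC)c(OC)cc1O[C@]1(OC)C=C(CC=C)C(=O)C=C1OC | intermediate
10 | copper(I) (R)-2-allyl-4-(2-allyl-4,5-dimethoxyphenoxy)-4,5-dimethoxycyclohexa-1,5-dien-1-olate (phosphine ligands omitted) | C=CCc1cc(OC)c(OC)cc1O[C@]1(OC)CC(CC=C)=C(O[Cu])C=C1OC | intermediate (not isolated)
11 | (4R,6S)-6-allyl-4-(2-allyl-4,5-dimethoxyphenoxy)-3,4-dimethoxycyclohex-2-en-1-one | C=CCc1cc(OC)c(OC)cc1O[C@]1(OC)C[C@H](CC=C)C(=O)C=C1OC | target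

**Total step count:** 5 (4 bond-forming steps plus one resolution).
**Longest linear sequence:** 5 steps from 3,4-dimethoxyphenol.

**Three steps most likely to fail**

Step 2. The cation may be intercepted differently: [3+2] annulation with retention of silicon, attack at C2, or arylation by the electron-rich product. The fallback sets out from 1 and comes back at 7. Phenol 1 is brominated regioselectively para to the 3-methoxy group (NBS, MeCN, 0 °C) to give 2-bromo-4,5-dimethoxyphenol F1. F1 is then cross-coupled with allylboronic acid pinacol ester (Pd(dppf)Cl2, CsF, THF, 70 °C) to give 7. Here the isolable halophenol, not the transient ketal cation, serves as the electrophilic ortho-carbon.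

Step 3. Acetate or adventitious water may capture the oxidised phenol (giving the quinone), or C–C coupling through the free ortho position may compete with O–C4 coupling. The fallback sets out from 7 and comes back at 8. Phenol 7 is first oxidised in methanol (PhI(OAc)2, MeOH, 0 °C) to 2-allyl-4,4,5-trimethoxycyclohexa-2,5-dien-1-one F2. F2 then undergoes acid-catalysed transketalisation with a second portion of 7 (PPTS 5 mol %, 5 Å sieves to remove methanol, toluene, 0 °C) to give 8. This separates the oxidation from the C–O bond formation.

Step 5. The facial selectivity of protonation is controlled only by the OMe/OAr difference at C4, so it may be modest (estimated about 4:1) or favour the (4R,6R)-epimer; that epimer is separable on silica. The fallback sets out from 9 and comes back at 11. The same CuH catalyst with PhMe2SiH but no alcohol gives the isolable silyl dienol ether [(R)-2-allyl-4-(2-allyl-4,5-dimethoxyphenoxy)-4,5-dimethoxycyclohexa-1,5-dien-1-yl]oxy(dimethyl)phenylsilane F3. F3 is protodesilylated at −78 °C with TBAF in the presence of a reagent-controlling proton donor (2,6-di-tert-butyl-4-methylphenol, or a chiral phenol if substrate bias is insufficient) to give 11. This replaces protonation inside the catalytic cycle with a separate, tunable kinetic protonation.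

**Further compounds**
F1 | step 2 | 2-bromo-4,5-dimethoxyphenol | COc1cc(O)c(Br)cc1OC
F2 | step 3 | 2-allyl-4,4,5-trimethoxycyclohexa-2,5-dien-1-one | C=CCC1=CC(OC)(OC)C(OC)=CC1=O
F3 | step 5 | [(R)-2-allyl-4-(2-allyl-4,5-dimethoxyphenoxy)-4,5-dimethoxycyclohexa-1,5-dien-1-yl]oxy(dimethyl)phenylsilane | C=CCc1cc(OC)c(OC)cc1O[C@]1(OC)CC(CC=C)=C(O[Si](C)(C)c2ccccc2)C=C1OC
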